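(The constants come from no measurement; the result is computed.)

A rate constant counted per molar and per hour becomes a time only when a concentration stands beside it, so that is where we begin with this flask.

starting complex 1.1 M (in portions, 2); incoming ligand 1.10 equiv; time 25 h; the portions of starting complex follow each other after 15 min, the first at the start

- why nothing more happens at 25 h, or that something still does (the incoming ligand has run out first / all of the starting complex has reacted / forward and back rates have come level / it is still moving)
- conversion of starting complex at 25 h
- amount of over-reaction product at 25 h, in percent of the starting complex charged

- the reaction counts as stopped when no species that holds the starting complex changes by six tenths of a point or more over the second half of the time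
- run time (flask): 25 h

    starting complex + incoming ligand ⇌ leaving ligand + complex with one exchanged (K1 = 18, k1 = 0.27 M⁻¹ h⁻¹)
    complex with one exchanged → over-reaction product (k2 = 0.64 h⁻¹)
    complex with one exchanged + incoming ligand ⇌ leaving ligand + complex with two exchanged (K3 = 1.5, k3 = 0.031 M⁻¹ h⁻¹)
    complex with two exchanged + incoming ligand ⇌ leaving ligand + complex with three exchanged (K4 = 12, k4 = 0.24 M⁻¹ h⁻¹)

Starting complex meets incoming ligand and gives leaving ligand and complex with one exchanged. That complex falls by itself to over-reaction product, or takes up a further ligand. We carry one time, the pairing time 3.37 h: one over the first rate constant times the full charge, the second-order half-life of two partners at equal charge.

In the first instants [incoming ligand] stands near 1.21 M, so each molecule of starting complex reacts at 0.327 h⁻¹. The second portion comes after 15 min, far sooner than the pairing time, so we treat the charge as one, and we drop the way back, with K1 at 18. Complex with one exchanged falls away at 0.64 h⁻¹, twice that rate, so at the start the two steps are of like size.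

Through the middle [incoming ligand] sinks and that gap widens. The side exit to complex with two exchanged is smaller than the main exit, at 5.86 % of it at the start, but each molecule taking it costs a second ligand, so our leftover should come out low.

By 25 h this flask has run 7.42 pairing times. Equal charges would leave 11.9 % of the starting complex. The 10.0 % excess of ligand, put into the same two-partner rate law, leaves 7.63 %, down from 16.8 % at mid-run. A fall of 9.2 percentage points over the second half means the flask is still moving. We commit to a conversion of 92.4 % and over-reaction product between 87.3 % and that figure.

The forecast also says it is still moving, with a lower conversion of 90 % and 86.5 % of over-reaction product, holding that “the first exchange is pulled forward as a nearly stoichiometric second-order reaction”. The simulation gives it is still moving, a conversion of 90.9 % and 88.1 % of over-reaction product.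

In this flask, after those 7.42 pairing times, 9.10 % of the starting complex stands against the 7.63 % we reckoned, while at 25.0 h the fall to over-reaction product uses complex with one exchanged 120 times as fast as the forward step to complex with two exchanged. In the neighbour flask charged at 0.28 M, the pairing time grows to 13.2 h, so the same run holds 1.89 pairing times, the same rule leaves 30.4 %, and that flask shows 30.9 % of its starting complex at 25.0 h.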